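## Structural features

The target is a chroman: benzene ring A, which carries the carboxylic acid at C6 (para to the ring oxygen), is fused to dihydropyran ring B. C2 of ring B is the only stereocentre, a quaternary (R)-configured carbon bonded to O1, a methyl group, C3 and C1' of the side chain; no second stereocentre stands next to it, so the task is one of absolute and not relative configuration. The side chain is a (1'E,3'E)-diene, C1'=C2'–C3'=C4'(CH3), followed by the C5'–C6' link and the 2,6,6-trimethylcyclohex-1-ene ring (ring C) with its tetrasubstituted alkene. Together with C2, its methyl group, C3 and C4, this chain makes up the twenty carbons of a diterpene joined to a 4-hydroxybenzoic acid. The fragile point is the O1–C2 bond: it is tertiary and dienylic, and its leaving group is a 4-carboxyphenoxide, so Brønsted acids, strong Lewis acids and zerovalent palladium can ionise it, which would racemise C2 or open ring B. The real difficulty is therefore to form ring C, classically an acid-mediated cation–alkene cyclisation, in a molecule whose stereocentre does not tolerate acid, while both diene geometries are kept. The key step uses the fact that ring C (C7' to C12', with the methyl groups on C8' and C12') is a folded geranyl terminus: in the open chain the alkenes C7'=C8' and C11'=C12' stand in a 1,5-relationship, and the next alkene, C3'=C4', is deactivated for a second ring closure by conjugation with C1'=C2'.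

## Logic of the disconnections

17 ⇒ 16. The C7'–C12' bond of ring C is cut (retro cation–alkene cyclisation). Ring C is the only part not available from a cheap acyclic terpene, and opening it costs no stereocentre and leaves a linear tetraene. The forward step must protonate only the terminal alkene, stop after one ring, lose the proton towards the tetrasubstituted alkene and leave O1–C2 alone; this excludes acids in solution and calls for an enzyme pocket.

16 ⇒ 15. The acid is traced back to its methyl ester, so that the carboxyl group is masked through the base and organometallic steps. The forward hydrolysis must be basic and the acidification gentle, because of the O1–C2 bond.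

15 ⇒ 10 + 13 (through 14). The C2'–C3' single bond of the diene and the C4'–CH3 bond are cut. This divides the molecule into a chiral chroman half and an achiral terpene half of similar size, and the trisubstituted 3'E alkene follows from syn methylmetalation of a terminal alkyne. The forward coupling must proceed with retention at both alkenyl carbons, tolerate the ester, and be fast and mild enough that zerovalent palladium does not ionise the allylic aryl ether.

13 ⇒ 11 (through 12). The alkyne is traced back to a methyl ketone, which is a bulk terpene with the 7'E alkene already in place. The forward step needs kinetic enolisation at the methyl group.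

10 ⇒ 9 ⇒ 8 ⇒ 7. The C1'=C2' bond is cut (one-carbon iodo-olefination of an aldehyde), the aldehyde is traced back to the primary alcohol and this to its silyl ether. C1' thus travels as a protected CH2O group through the strongly basic steps. The forward olefination must be E-selective on a hindered aldehyde; 9 has no α-hydrogen and cannot epimerise.

7 ⇒ 6. The O1–C8a bond is cut. In the forward sense the tertiary alkoxide attacks the arene, so no bond to the stereocentre is made or broken, and the para ester that the target needs anyway activates the fluoride. The demand is a nucleophilic aromatic substitution with only moderate activation and without silyl migration.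

6 ⇒ 3 + 4 (through 5). The C4–C4a bond is cut. Coupling a primary alkylborane with an aryl bromide is dependable and tolerates the ester, the fluoride and the free tertiary alcohol. The forward step needs terminal hydroboration and reaction at C–Br only.

3 ⇒ 2 ⇒ 1. The terminal alkene carbon (the later C4) is removed to return to the epoxide, and the silyl group is removed. 1 is a chiral-pool epoxide that already holds the quaternary carbon with oxygen, methyl and two different CH2 arms. The forward steps must attack only the unsubstituted epoxide carbon and must protect the alcohol.

## Other disconnections considered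

Alternative 1: The cut goes through ring A (C4a–C8a and C5–C6), so that rings A and B both arise from a pyridazine ether with a tethered alkyne, A1. Heating A1 should give an intramolecular inverse-demand Diels–Alder addition across the pyridazine carbons, loss of N2, and the chroman A2.
- In its favour: both rings form in one metal-free, neutral step, the ester position is fixed by the pyridazine, and the stereocentre comes from the same epoxide as in the chosen plan and is not touched. The aryl ether bond would be made on a halopyridazine, which is far more activated than the fluorobenzoate of step 4; on this point the alternative is the better.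
- Against it: an unactivated alkyne and an alkoxy-substituted pyridazine would need a high temperature, and the tertiary alkynol needs a propargylation of the epoxide with its propargyl/allenyl ambiguity.
- Comparison: A2 is only the tert-butyldimethylsilyl analogue of 7, so the alternative replaces steps 2 to 4 and nothing else; the side chain and ring C remain to be made as in the chosen plan. Step economy is equal (three steps from the silylated epoxide in both cases). The chosen plan trades the easier ether formation for milder temperatures.

Alternative 2: The cuts are C4–C4a and O1–C2. The iodophenol A3 and the 1,4-diene A4 would be joined under Pd(OAc)2 and a chiral phosphoramidite by arylpalladation, chain walking to a π-allyl and phenoxide attack at the methyl-bearing terminus, giving the vinyl chroman A5.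
- In its favour: one step from two achiral commercial compounds. Oxidative cleavage of the vinyl group of A5 would give 9 after two steps instead of six; on step and atom economy the alternative is clearly the better.
- Against it: the stereocentre would be created by the catalyst in a C–O bond formation at an allyl terminus whose two carbon substituents (methyl and the CH2CH2 tether) differ little, so the enantiomeric purity would rest on a ligand search. Release of a diene after β-hydride elimination would compete with re-addition.
- Comparison: three organometallic events must follow each other in one cycle, whereas the chosen plan takes the centre from the chiral pool and never breaks a bond to it. The alternative wins on length and the chosen plan on stereochemical security; ring C is not addressed by either.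

Alternative 3: The cut is O1–C2 with the whole side chain present. Pd2(dba)3 (zerovalent palladium) and the chiral trans-1,2-diaminocyclohexane bis(2-diphenylphosphinobenzamide) ligand would ionise the bis-allylic carbonate A6 to a pentadienyl complex, and the phenol would close ring B to give A7, the methyl ester of 17.
- In its favour: the route is convergent, ring C can be bought ready-made in a commercial C13 ketone, and only a saponification follows. It needs no reaction beyond known chemistry, which makes it the better on certainty of the ring C question.
- Against it: the pentadienyl complex has three electrophilic positions and can change its geometry, so the 1'E,3'E diene and the ring size both depend on the catalyst. The quaternary centre has two similar carbon substituents. The product is itself an ionisable dienylic aryl ether in the presence of zerovalent palladium, so its configuration could erode.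
- Comparison: the step count should be similar to that of the chosen plan, since A6 needs a multi-step assembly. The alternative sets the stereocentre and ring B in one late step, while the chosen plan has it fixed from step 1 and uses the late step only for a stereochemically silent ring closure.

Key step: step 11

Assumption: a squalene–hopene cyclase variant that accepts 16 is taken to be obtainable by active-site mutagenesis and screening; the route to 16 does not depend on it.

Remark: 1 is (S) and all later compounds are (R) at the same carbon only because the CIP priorities change; no bond to this carbon is broken after step 1.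

Remark: the aryl–C4 bond is made by hydroboration and Suzuki–Miyaura coupling, because direct opening of a 2,2-disubstituted epoxide by an ester-bearing benzylic zinc reagent is poorly supported and Lewis-acid activation risks rearrangement of the epoxide.

## Route

Step 1
Reactants: 1 (S)-2-methylglycidol
Product: 2 tert-butyl{[(2R)-2-methyloxiran-2-yl]methoxy}diphenylsilane
Conditions: TBDPSCl, imidazole, CH2Cl2, 0 °C to rt
Reagents that add atoms: tert-butyl(chloro)diphenylsilane, CC(C)(C)[Si](Cl)(c1ccccc1)c1ccccc1
Why: Silylation of a primary alcohol under weakly basic conditions; the bulky diphenylsilyl group is chosen because it should not migrate to the neighbouring tertiary alkoxide in step 4.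

Step 2
Reactants: 2 tert-butyl{[(2R)-2-methyloxiran-2-yl]methoxy}diphenylsilane
Product: 3 (2R)-1-[(tert-butyldiphenylsilyl)oxy]-2-methylbut-3-en-2-ol
Conditions: Me3S+ I− (3 equiv), n-BuLi (2.9 equiv), THF, −10 °C to rt
Reagents that add atoms: trimethylsulfonium iodide, C[S+](C)C.[I-]
Why: Sulfonium ylide one-carbon homologation of an epoxide to an allylic alcohol: the ylide opens the epoxide at its CH2 carbon and a second equivalent turns the betaine into the vinyl carbinol with loss of dimethyl sulfide. The quaternary C–O bond is not broken, so the configuration is retained.

Step 3
Reactants: 3 (2R)-1-[(tert-butyldiphenylsilyl)oxy]-2-methylbut-3-en-2-ol; 4 methyl 3-bromo-4-fluorobenzoate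
Product: 6 methyl 3-[(3R)-4-[(tert-butyldiphenylsilyl)oxy]-3-hydroxy-3-methylbutyl]-4-fluorobenzoate, via B-alkyl-9-BBN borane 5 (not isolated)
Conditions: 9-BBN (2.2 equiv), THF, 0 °C to rt; then 4, Pd(dppf)Cl2 (5 mol %), aq. K3PO4, THF/DMF, 60 °C
Reagents that add atoms: none
Why: Anti-Markovnikov hydroboration of the vinyl group followed by B-alkyl Suzuki–Miyaura coupling at C–Br; the C–F bond, the ester and the hindered tertiary alcohol should be tolerated, the excess borane covering any O–B formation.

Step 4
Reactants: 6 methyl 3-[(3R)-4-[(tert-butyldiphenylsilyl)oxy]-3-hydroxy-3-methylbutyl]-4-fluorobenzoate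
Product: 7 methyl (2R)-2-{[(tert-butyldiphenylsilyl)oxy]methyl}-2-methylchroman-6-carboxylate
Conditions: KN(SiMe3)2 (1.1 equiv), THF, 0 °C to 50 °C
Reagents that add atoms: none
Why: Intramolecular nucleophilic aromatic substitution: the tertiary potassium alkoxide attacks the fluorine-bearing carbon, which the para ester activates, and closes ring B as a six-membered ring. The non-nucleophilic amide base should spare the ester, and the stereocentre only carries the nucleophile.

Step 5
Reactants: 7 methyl (2R)-2-{[(tert-butyldiphenylsilyl)oxy]methyl}-2-methylchroman-6-carboxylate
Product: 8 methyl (2R)-2-(hydroxymethyl)-2-methylchroman-6-carboxylate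
Conditions: Bu4NF, AcOH, THF, rt to 40 °C
Reagents that add atoms: none
Why: Fluoride cleavage of the silyl ether; buffering with acetic acid keeps the medium from attacking the methyl ester.

Step 6
Reactants: 8 methyl (2R)-2-(hydroxymethyl)-2-methylchroman-6-carboxylate
Product: 9 methyl (2R)-2-formyl-2-methylchroman-6-carboxylate
Conditions: Dess–Martin periodinane, CH2Cl2, 0 °C to rt
Reagents that add atoms: none
Why: Dess–Martin oxidation of a neopentyl-type primary alcohol under neutral conditions; the aldehyde has no α-hydrogen and therefore cannot epimerise.

Step 7
Reactants: 9 methyl (2R)-2-formyl-2-methylchroman-6-carboxylate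
Product: 10 methyl (2R)-2-[(E)-2-iodoethenyl]-2-methylchroman-6-carboxylate
Conditions: CrCl2 (6 equiv), CHI3 (2 equiv), THF/1,4-dioxane, 0 °C to rt, dark
Reagents that add atoms: iodoform, IC(I)I
Why: Takai olefination: CrCl2 (divalent chromium) reduces iodoform to a geminal dichromium species that adds to the aldehyde and eliminates to the E vinyl iodide, the bulk of the quaternary carbon reinforcing the E preference. The aryl ester is inert to organochromium reagents.

Step 8
Reactants: 11 geranylacetone
Product: 13 (5E)-6,10-dimethylundeca-5,9-dien-1-yne, via enol diethyl phosphate 12 (not isolated)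
Conditions: LiN(iPr)2, THF, −78 °C; ClP(O)(OEt)2, −78 °C to rt; then LiN(iPr)2 (2.3 equiv), −78 °C to rt; H2O
Reagents that add atoms: none
Why: Methyl ketone to terminal alkyne conversion: kinetic enolisation at the methyl group, O-phosphorylation and base-induced β-elimination of the enol phosphate to the acetylide. The isolated trisubstituted alkenes are not affected.

Step 9
Reactants: 13 (5E)-6,10-dimethylundeca-5,9-dien-1-yne; 10 methyl (2R)-2-[(E)-2-iodoethenyl]-2-methylchroman-6-carboxylate
Product: 15 methyl (2R)-2-methyl-2-[(1E,3E,7E)-4,8,12-trimethyltrideca-1,3,7,11-tetraen-1-yl]chroman-6-carboxylate, via alkenyldimethylalane 14 (not isolated)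
Conditions: Me3Al (2 equiv), Cp2ZrCl2 (0.25 equiv), CH2Cl2, 0 °C to rt; volatiles removed; then 10, ZnCl2 (0.5 equiv), Pd(PPh3)4 (5 mol %), THF, 0 °C to rt
Reagents that add atoms: trimethylaluminium, C[Al](C)C
Why: Zirconium-catalysed syn carboalumination of the terminal alkyne sets the 3'E trisubstituted alkene, and the Negishi coupling, with ZnCl2 as transmetalation shuttle, joins it to the E vinyl iodide with retention at both carbons. Excess Me3Al is removed before the ester-bearing partner is added.

Step 10
Reactants: 15 methyl (2R)-2-methyl-2-[(1E,3E,7E)-4,8,12-trimethyltrideca-1,3,7,11-tetraen-1-yl]chroman-6-carboxylate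
Product: 16 (2R)-2-methyl-2-[(1E,3E,7E)-4,8,12-trimethyltrideca-1,3,7,11-tetraen-1-yl]chroman-6-carboxylic acid
Conditions: LiOH·H2O, THF/MeOH/H2O, rt to 40 °C; then aq. citric acid to pH 5, 0 °C
Reagents that add atoms: lithium hydroxide, [Li+].[OH-]
Why: Saponification of a methyl benzoate by acyl–oxygen cleavage; the aryl ether and the polyene are stable to base, and acidification with a weak acid in the cold should not ionise the O1–C2 bond.

Step 11
Reactants: 16 (2R)-2-methyl-2-[(1E,3E,7E)-4,8,12-trimethyltrideca-1,3,7,11-tetraen-1-yl]chroman-6-carboxylic acid
Product: 17 (2R)-2-methyl-2-[(1E,3E)-4-methyl-6-(2,6,6-trimethylcyclohex-1-en-1-yl)hexa-1,3-dien-1-yl]chroman-6-carboxylic acid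
Conditions: engineered squalene–hopene cyclase variant (Alicyclobacillus acidocaldarius enzyme, E. coli whole cells), citrate buffer pH 6.0, 0.2% Triton X-100, 30–45 °C; EtOAc extraction, SiO2
Reagents that add atoms: none
Why: Proposed new method: the central aspartic acid of the DXDD motif of the cyclase is expected to protonate C11' of the terminal alkene of 16 held in a chair fold, the C7'=C8' alkene then attacks the C12' cation through C7' (a 6-endo closure with respect to the attacking alkene, forming C7'–C12' and ring C with the charge at C8'), and loss of the C7' proton to an active-site base gives the tetrasubstituted alkene of 17. The closest known reaction type is the truncated, monocyclising proton-initiated cyclisation of short polyprenoids such as homofarnesic acid, geranylacetone and farnesol-type substrates by variants of this enzyme; a chain with a conjugated diene and a chroman carboxylate has not been cyclised in this way. No stereocentre is formed, and C2 lies far from the catalytic acid, so its configuration should stay as it is. The step needs protonation of the terminal alkene only, which head-first binding of the lipophilic prenyl end, with the carboxylate at the channel mouth, should secure. It needs termination after one ring: a second six-membered closure would have to go through C3' and would cost the diene its conjugation, and bulky residues introduced around the second-ring pocket should reinforce this. It needs proton loss towards C7' and not towards C9' or the C8' methyl group, which is to be tuned through the position of the base during variant screening. The near-neutral buffer and the enclosed active site keep acid away from the O1–C2 bond, which an acid in solution would ionise.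

## Compound list

1 | (S)-2-methylglycidol, [(2S)-2-methyloxiran-2-yl]methanol | OC[C@@]1(C)CO1 | starting material
2 | tert-butyl{[(2R)-2-methyloxiran-2-yl]methoxy}diphenylsilane | CC(C)(C)[Si](OC[C@@]1(C)CO1)(c1ccccc1)c1ccccc1 | intermediate
3 | (2R)-1-[(tert-butyldiphenylsilyl)oxy]-2-methylbut-3-en-2-ol | CC(C)(C)[Si](OC[C@@](O)(C)C=C)(c1ccccc1)c1ccccc1 | intermediate
4 | methyl 3-bromo-4-fluorobenzoate | COC(=O)c1ccc(F)c(Br)c1 | starting material
5 | (2R)-4-(9-borabicyclo[3.3.1]nonan-9-yl)-1-[(tert-butyldiphenylsilyl)oxy]-2-methylbutan-2-ol (formed in the flask, not isolated) | CC(C)(C)[Si](OC[C@@](O)(C)CCB1C2CCCC1CCC2)(c1ccccc1)c1ccccc1 | intermediate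
6 | methyl 3-[(3R)-4-[(tert-butyldiphenylsilyl)oxy]-3-hydroxy-3-methylbutyl]-4-fluorobenzoate | COC(=O)c1ccc(F)c(CC[C@@](C)(O)CO[Si](c2ccccc2)(c2ccccc2)C(C)(C)C)c1 | intermediate
7 | methyl (2R)-2-{[(tert-butyldiphenylsilyl)oxy]methyl}-2-methylchroman-6-carboxylate | CC(C)(C)[Si](OC[C@@]1(C)CCc2cc(C(=O)OC)ccc2O1)(c1ccccc1)c1ccccc1 | intermediate
8 | methyl (2R)-2-(hydroxymethyl)-2-methylchroman-6-carboxylate | OC[C@@]1(C)CCc2cc(C(=O)OC)ccc2O1 | intermediate
9 | methyl (2R)-2-formyl-2-methylchroman-6-carboxylate | O=C[C@@]1(C)CCc2cc(C(=O)OC)ccc2O1 | intermediate
10 | methyl (2R)-2-[(E)-2-iodoethenyl]-2-methylchroman-6-carboxylate | I/C=C/[C@@]1(C)CCc2cc(C(=O)OC)ccc2O1 | intermediate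
11 | geranylacetone, (5E)-6,10-dimethylundeca-5,9-dien-2-one | CC(C)=CCC/C(C)=C/CCC(C)=O | starting material
12 | diethyl (5E)-6,10-dimethylundeca-1,5,9-trien-2-yl phosphate (formed in the flask, not isolated) | CC(C)=CCC/C(C)=C/CCC(=C)OP(=O)(OCC)OCC | intermediate
13 | (5E)-6,10-dimethylundeca-5,9-dien-1-yne | CC(C)=CCC/C(C)=C/CCC#C | intermediate
14 | dimethyl[(1E,5E)-2,6,10-trimethylundeca-1,5,9-trien-1-yl]alumane (formed in the flask, not isolated) | CC(C)=CCC/C(C)=C/CC/C(C)=C/[Al](C)C | intermediate
15 | methyl (2R)-2-methyl-2-[(1E,3E,7E)-4,8,12-trimethyltrideca-1,3,7,11-tetraen-1-yl]chroman-6-carboxylate | CC(C)=CCC/C(C)=C/CC/C(C)=C/C=C/[C@@]1(C)CCc2cc(C(=O)OC)ccc2O1 | intermediate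
16 | (2R)-2-methyl-2-[(1E,3E,7E)-4,8,12-trimethyltrideca-1,3,7,11-tetraen-1-yl]chroman-6-carboxylic acid | CC(C)=CCC/C(C)=C/CC/C(C)=C/C=C/[C@@]1(C)CCc2cc(C(=O)O)ccc2O1 | intermediate
17 | (2R)-2-methyl-2-[(1E,3E)-4-methyl-6-(2,6,6-trimethylcyclohex-1-en-1-yl)hexa-1,3-dien-1-yl]chroman-6-carboxylic acid | CC1=C(CC/C(C)=C/C=C/[C@@]2(C)CCc3cc(C(=O)O)ccc3O2)C(C)(C)CCC1 | target

## Step count and least certain steps

Total: 11 steps. Longest linear sequence: 10 steps (steps 1 to 7, then 9, 10 and 11); the terpene branch contributes step 8.

**Step 11 (key step, proposed new method).**
- What may go wrong: no productive binding of a substrate with a bulky chroman carboxylate tail. A second closure through C4' to a five-membered ring and an allylic cation. Proton loss to the exocyclic or the C8'=C9' isomer. Capture of the C8' cation by water. Acid-assisted ionisation of O1–C2 if low pH and high temperature are needed for turnover.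
- Fallback by known chemistry, setting out from 10 and coming back at 17: ring C is bought instead of made. Dihydro-β-ionone F1 would be converted as in step 8, through its enol diethyl phosphate F2, into 2-(but-3-yn-1-yl)-1,3,3-trimethylcyclohex-1-ene F3. Carboalumination as in step 9 would give the alkenyldimethylalane F4, and Negishi coupling with 10 would give the methyl ester of 17 F5 (identical with A7). Saponification as in step 10 would give 17.

**Step 9.**
- What may go wrong: ionisation of the allylic or dienylic aryl ether by zerovalent palladium or by the aluminium and zinc halides, with erosion of the configuration at C2 or opening of ring B. Attack of residual Me3Al on the ester. Incomplete carboalumination.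
- Fallback without palladium or Lewis acid, setting out from 9 and coming back at 15 (steps 7 and 8 are then not needed): (2E,6E)-farnesyl bromide F6 and PBu3 would give tributyl[(2E,6E)-farnesyl]phosphonium bromide F7. n-BuLi in THF at −78 °C would give the allylic tributylphosphonium ylide F8, which should react with 9 in an E-selective Wittig olefination to give 15. Any 1'Z isomer would have to be separated.

**Step 4.**
- What may go wrong: slow substitution, because one para ester is only a moderate activator. Migration of the silyl group to the tertiary alkoxide followed by closure of a seven-membered ether. Attack of the base on the ester.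
- Fallback, setting out from 3 (through 5) and coming back at 7: Suzuki–Miyaura coupling with methyl 3-bromo-4-chlorobenzoate F9 at C–Br would give methyl 4-chloro-3-[(3R)-4-[(tert-butyldiphenylsilyl)oxy]-3-hydroxy-3-methylbutyl]benzoate F10. A palladium-catalysed intramolecular C–O coupling (Pd(OAc)2, 2-(di-tert-butylphosphino)-1,1'-binaphthyl, Cs2CO3, toluene, 80 °C) would then close ring B under a weak base.

**Step 2.**
- What may go wrong: slow opening of the hindered epoxide by the ylide, or closure of the betaine to an oxetane instead of elimination.
- Fallback, setting out from 2 and coming back at 3: PhSCH2Li (from thioanisole, n-BuLi and DABCO in THF at 0 °C) would open the epoxide to (2R)-1-[(tert-butyldiphenylsilyl)oxy]-2-methyl-4-(phenylsulfanyl)butan-2-ol F11. NaIO4 in aqueous methanol would give the sulfoxide (2R)-1-[(tert-butyldiphenylsilyl)oxy]-2-methyl-4-(phenylsulfinyl)butan-2-ol F12. Thermal syn elimination (toluene, CaCO3, 110 °C) would give 3.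

## Further compounds

F1 | step 11 | 4-(2,6,6-trimethylcyclohex-1-en-1-yl)butan-2-one (dihydro-β-ionone) | CC1=C(CCC(C)=O)C(C)(C)CCC1
F2 | step 11 | diethyl 4-(2,6,6-trimethylcyclohex-1-en-1-yl)but-1-en-2-yl phosphate | C=C(CCC1=C(C)CCCC1(C)C)OP(=O)(OCC)OCC
F3 | step 11 | 2-(but-3-yn-1-yl)-1,3,3-trimethylcyclohex-1-ene | C#CCCC1=C(C)CCCC1(C)C
F4 | step 11 | dimethyl[(1E)-2-methyl-4-(2,6,6-trimethylcyclohex-1-en-1-yl)but-1-en-1-yl]alumane | C[Al](C)/C=C(\C)CCC1=C(C)CCCC1(C)C
F5 | step 11 | methyl (2R)-2-methyl-2-[(1E,3E)-4-methyl-6-(2,6,6-trimethylcyclohex-1-en-1-yl)hexa-1,3-dien-1-yl]chroman-6-carboxylate | CC1=C(CC/C(C)=C/C=C/[C@@]2(C)CCc3cc(C(=O)OC)ccc3O2)C(C)(C)CCC1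
F6 | step 9 | (2E,6E)-farnesyl bromide, (2E,6E)-1-bromo-3,7,11-trimethyldodeca-2,6,10-triene | CC(C)=CCC/C(C)=C/CC/C(C)=C/CBr
F7 | step 9 | tributyl[(2E,6E)-3,7,11-trimethyldodeca-2,6,10-trien-1-yl]phosphonium bromide | CC(C)=CCC/C(C)=C/CC/C(C)=C/C[P+](CCCC)(CCCC)CCCC.[Br-]
F8 | step 9 | tributyl[(2E,6E)-3,7,11-trimethyldodeca-2,6,10-trien-1-ylidene]phosphorane | CC(C)=CCC/C(C)=C/CC/C(C)=C/C=P(CCCC)(CCCC)CCCC
F9 | step 4 | methyl 3-bromo-4-chlorobenzoate | COC(=O)c1ccc(Cl)c(Br)c1
F10 | step 4 | methyl 4-chloro-3-[(3R)-4-[(tert-butyldiphenylsilyl)oxy]-3-hydroxy-3-methylbutyl]benzoate | COC(=O)c1ccc(Cl)c(CC[C@@](C)(O)CO[Si](c2ccccc2)(c2ccccc2)C(C)(C)C)c1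
F11 | step 2 | (2R)-1-[(tert-butyldiphenylsilyl)oxy]-2-methyl-4-(phenylsulfanyl)butan-2-ol | CC(C)(C)[Si](OC[C@@](O)(C)CCSc1ccccc1)(c1ccccc1)c1ccccc1
F12 | step 2 | (2R)-1-[(tert-butyldiphenylsilyl)oxy]-2-methyl-4-(phenylsulfinyl)butan-2-ol (both sulfur epimers) | CC(C)(C)[Si](OC[C@@](O)(C)CCS(=O)c1ccccc1)(c1ccccc1)c1ccccc1
A1 | alternative 1 | methyl 6-{[(2R)-1-[(tert-butyldimethylsilyl)oxy]-2-methylhex-5-yn-2-yl]oxy}pyridazine-3-carboxylate | CC(C)(C)[Si](C)(C)OC[C@@](C)(CCC#C)Oc1ccc(C(=O)OC)nn1
A2 | alternative 1 | methyl (2R)-2-[(tert-butyldimethylsilyloxy)methyl]-2-methylchroman-6-carboxylate | CC(C)(C)[Si](C)(C)OC[C@@]1(C)CCc2cc(C(=O)OC)ccc2O1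
A3 | alternative 2 | methyl 4-hydroxy-3-iodobenzoate | COC(=O)c1ccc(O)c(I)c1
A4 | alternative 2 | 3-methylpenta-1,4-diene | C=CC(C)C=C
A5 | alternative 2 | methyl (2R)-2-ethenyl-2-methylchroman-6-carboxylate | C=C[C@@]1(C)CCc2cc(C(=O)OC)ccc2O1
A6 | alternative 3 | methyl 4-hydroxy-3-[(3E,6E)-5-[(methoxycarbonyl)oxy]-3,7-dimethyl-9-(2,6,6-trimethylcyclohex-1-en-1-yl)nona-3,6-dien-1-yl]benzoate (racemic at C5) | COC(=O)OC(/C=C(\C)CCc1cc(C(=O)OC)ccc1O)/C=C(\C)CCC1=C(C)CCCC1(C)C
A7 | alternative 3 | methyl (2R)-2-methyl-2-[(1E,3E)-4-methyl-6-(2,6,6-trimethylcyclohex-1-en-1-yl)hexa-1,3-dien-1-yl]chroman-6-carboxylate | CC1=C(CC/C(C)=C/C=C/[C@@]2(C)CCc3cc(C(=O)OC)ccc3O2)C(C)(C)CCC1
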